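**Retrosynthetic overview** (ring A = pyrrole, B = five-membered lactam fused to A, C = piperidine, D = imidazoline)
1. Feature: the carbinolamine carbon of ring D (bonded to OH, to ring D N3, to the triamino aminal carbon shared by rings B, C and D, and to the last CH2 of ring C) is a ring D acyl-isothiourea carbonyl carbon that has taken up the terminal carbon of the propyl chain on the ring B lactam nitrogen.
2. Endgame disconnections: two C–Br bonds on ring A, the N-Boc group, and the C2–NH2 bond of ring D (from SMe and ammonia), leading back to a Boc/SMe-protected debromo tetracycle.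
3. Key disconnection: the CH2–C(OH) bond of ring C, giving a spiro A-B/D compound with an N-(3-iodopropyl) chain; ring C is closed by a SmI2 Barbier addition.
4. Spiro carbon: the ring D C–N and amide bonds go back to an α-chloro aminal ester and S-methylisothiourea; the ring B aminal goes back to a pyrrole-2-carboxamide and ethyl glyoxylate. The racemate is resolved once, after Boc protection.
5. Ring order: A (bought), B (step 2), D (step 3), C (step 8).

Key step: step 8

**Remarks on the chemistry**
- Atom labels: ring B has C1 (C=O) and N2 (lactam N); ring D has N1, C2, N3, C4 (carbonyl, later carbinol) and C5 (the spiro, later aminal, carbon).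
- Assumption: in step 4 the Boc group is taken to end on ring D N1 (the isomer that keeps the C2=N3–C4=O conjugation); the N3 isomer also has no N–H and would lead to the same target after steps 9 and 10.
- Design: the spiro carbon is not made by double condensation on an imidazole-4,5-dione, because its oxamide-type carbonyls open by acyl transfer with N-nucleophiles and water is too poor a leaving group for the aminal closure. A chloride placed by enolate chemistry is used instead. No catalytic asymmetric C–N bond formation at a triamino carbon is established, so the racemate is resolved; the absolute configuration is to be assigned by anomalous-dispersion X-ray analysis of the iodide of step 7.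

**Step 1**
Reactants: 1 2,2,2-trichloro-1-(1H-pyrrol-2-yl)ethanone; 2 3-[(tert-butyldimethylsilyl)oxy]propan-1-amine
Product: 3 N-{3-[(tert-butyldimethylsilyl)oxy]propyl}-1H-pyrrole-2-carboxamide
Conditions: Et3N, MeCN, rt
Reagents that add atoms: none
Why: Haloform-type acyl substitution: the primary amine adds to the trichloromethyl ketone and trichloromethanide leaves as chloroform, so nitrogen is acylated without touching the pyrrole N–H.

**Step 2**
Reactants: 3 N-{3-[(tert-butyldimethylsilyl)oxy]propyl}-1H-pyrrole-2-carboxamide; 4 ethyl glyoxylate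
Product: 5 ethyl (±)-2-{3-[(tert-butyldimethylsilyl)oxy]propyl}-1-oxo-2,3-dihydro-1H-pyrrolo[1,2-c]imidazole-3-carboxylate
Conditions: 4 (50% in toluene, 1.5 equiv), camphor-10-sulfonic acid (10 mol %), 4 Å MS, toluene, 80 °C
Reagents that add atoms: none
Why: Acid-catalysed N,N-acetalisation: the amide N–H and the electron-poor aldehyde give a hemiaminal, ionisation gives an N-acyliminium ion, and the pyrrole nitrogen closes ring B (the 2-acyl group deactivates the pyrrole carbons toward Mannich attack); the new stereocentre is racemic and is erased in step 3.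

**Step 3**
Reactants: 5 ethyl (±)-2-{3-[(tert-butyldimethylsilyl)oxy]propyl}-1-oxo-2,3-dihydro-1H-pyrrolo[1,2-c]imidazole-3-carboxylate; 6 S-methylisothiourea hemisulfate
Product: 8 (±)-2'-{3-[(tert-butyldimethylsilyl)oxy]propyl}-2-(methylsulfanyl)-1H-spiro[imidazole-5,3'-pyrrolo[1,2-c]imidazole]-1',4(2'H)-dione, via α-chloro aminal ester 7 (not isolated)
Conditions: LiN(iPr)2, THF, −78 °C; C2Cl6, −78 → 0 °C; then 6, K2CO3, DMF, 0 → 50 °C
Reagents that add atoms: none
Why: Enolate chlorination by C2Cl6 puts a leaving group on the carbon flanked by N2, the pyrrole nitrogen and the ester, and the classical imidazol-4-one synthesis from an α-halo ester and an amidine-type N,N-dinucleophile follows: chloride leaves with N-acyliminium-type assistance, one isothiourea nitrogen bonds to that carbon and the other closes on the ester (5-exo-trig), the acidic N–H of the product driving the sequence; the spiro carbon forms racemic.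

**Step 4**
Reactants: 8 (±)-spiro N–H acyl-isothiourea
Product: 9 tert-butyl (±)-2'-{3-[(tert-butyldimethylsilyl)oxy]propyl}-2-(methylsulfanyl)-1',4-dioxo-1',2'-dihydro-4H-spiro[imidazole-5,3'-pyrrolo[1,2-c]imidazole]-1-carboxylate
Conditions: Boc2O, 4-(dimethylamino)pyridine (20 mol %), Et3N, CH2Cl2, rt
Reagents that add atoms: di-tert-butyl dicarbonate, CC(C)(C)OC(=O)OC(=O)OC(C)(C)C
Why: Nucleophile-catalysed N-acylation of the only N–H under equilibrating conditions, expected to settle on N1 where the acyl-imine conjugation of ring D is kept; it removes the acidic proton that would quench the organometallic of step 8 and shuts the base-induced loss of pyrrolide by which the spiro carbon could racemise.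

**Step 5**
Reactants: 9 (±)-N1-Boc spiro silyl ether
Product: 10 (R)-enantiomer of 9, tert-butyl (5R)-2'-{3-[(tert-butyldimethylsilyl)oxy]propyl}-2-(methylsulfanyl)-1',4-dioxo-1',2'-dihydro-4H-spiro[imidazole-5,3'-pyrrolo[1,2-c]imidazole]-1-carboxylate
Conditions: preparative SFC, amylose tris(3,5-dimethylphenylcarbamate) phase, CO2/iPrOH
Reagents that add atoms: none
Why: Chromatographic resolution of enantiomers on a chiral stationary phase; 9 has no N–H and its spiro carbon (three acylated or aromatic nitrogens and an acyl group) cannot ionise easily, so the separated enantiomer should keep its configuration through steps 6 to 8.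

**Step 6**
Reactants: 10 (R)-N1-Boc spiro silyl ether
Product: 11 tert-butyl (5R)-2'-(3-hydroxypropyl)-2-(methylsulfanyl)-1',4-dioxo-1',2'-dihydro-4H-spiro[imidazole-5,3'-pyrrolo[1,2-c]imidazole]-1-carboxylate
Conditions: HF·pyridine, pyridine, THF, 0 °C → rt
Reagents that add atoms: none
Why: Fluoride-driven desilylation (strong Si–F bond) under buffered, non-basic conditions that leave the Boc group and the acyl-isothiourea untouched.

**Step 7**
Reactants: 11 (R)-spiro alcohol
Product: 12 tert-butyl (5R)-2'-(3-iodopropyl)-2-(methylsulfanyl)-1',4-dioxo-1',2'-dihydro-4H-spiro[imidazole-5,3'-pyrrolo[1,2-c]imidazole]-1-carboxylate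
Conditions: I2, PPh3, imidazole, CH2Cl2, 0 °C → rt, dark
Reagents that add atoms: iodine, II
Why: Appel-type iodination: the alkoxyphosphonium ion of the primary alcohol is displaced by iodide (SN2) under neutral conditions, and no nucleophilic nitrogen remains to alkylate.

**Step 8**
Reactants: 12 (R)-spiro iodide
Product: 14 tetracyclic carbinolamine (rings A–D; SMe at ring D C2; Boc on ring D N1; both pyrrole positions H; R at the carbinol carbon and R at the aminal carbon), via alkylsamarium diiodide 13 (not isolated)
Conditions: SmI2 (2.5 equiv), NiI2 (2 mol %), THF, 0 °C, slow addition of 12; aq NH4Cl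
Reagents that add atoms: none
Why: SmI2 reduces NiI2 to zerovalent nickel, which activates the primary C–I bond, and alkyl transfer to trivalent samarium gives alkylsamarium 13, which adds to the ring D C4 carbonyl (Barbier addition); the closest known reaction is the SmI2-mediated cyclisation of N-(ω-iodoalkyl) imides to bicyclic hydroxy lactams. Ring C closes in the 6-exo-trig mode (chain carbon onto the exocyclic C=O; ring atoms N2, C5, C4 and three CH2). The carbinol stereocentre is controlled by the spiro carbon: the tether hangs from N2 on one face of ring D and can deliver carbon only to that face, so OH ends cis to the pyrrole nitrogen (cis C/D fusion, the only geometrically possible one), and ring–chain tautomerism of the carbinolamine would correct a wrong closure. The step needs C–I activation to outrun electron transfer to the ring D carbonyl, which the nickel catalyst at 0 °C without HMPA should secure, since a carbonyl at the carboxylic acid oxidation level is reduced far less readily than a ketone. It also needs the ring D carbonyl to win over the other carbonyls: it is an N-acyl-imine carbonyl with no amide resonance from N3, whereas the ring B lactam carbonyl is deactivated by the pyrrole and the Boc carbonyl would require a seven-membered ring. No N–H, O–H or aryl bromide is present to quench the organometallic or to compete for the reductant.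

**Step 9**
Reactants: 14 tetracyclic S-methyl carbinolamine
Product: 15 N1-Boc 2-aminoimidazoline tetracycle (NH2 in place of SMe; R at the carbinol carbon and R at the aminal carbon)
Conditions: NH3 (7 M in MeOH), sealed tube, 50 °C
Reagents that add atoms: ammonia, N
Why: Addition–elimination at the isothiourea carbon, activated by the N-Boc group (guanidine synthesis by aminolysis of an S-methylisothiourea), with methanethiolate as the leaving group.

**Step 10**
Reactants: 15 N1-Boc 2-aminoimidazoline tetracycle
Product: 16 debromo target (free 2-aminoimidazoline; R at the carbinol carbon and R at the aminal carbon; handled as its trifluoroacetate and drawn neutral)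
Conditions: TFA/CH2Cl2 (1:4), 0 °C → rt
Reagents that add atoms: none
Why: Acidolysis of the tert-butyl carbamate (loss of 2-methylpropene and CO2); the guanidinium, the aminal and the carbinolamine should tolerate TFA, and water can return to an ionised carbinol carbon only on the cis face.

**Step 11**
Reactants: 16 debromo target
Product: 17 target, NC1=N[C@@]2(O)CCCN3C(=O)c4cc(Br)c(Br)n4[C@@]32N1 (R at the carbinol carbon; the aminal carbon is now S only because bromine raises the CIP rank of the pyrrole nitrogen)
Conditions: NBS (2.05 equiv), MeCN, TFA (2 equiv), 0 °C; aq NaHCO3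
Reagents that add atoms: N-bromosuccinimide, O=C1CCC(=O)N1Br
Why: Electrophilic aromatic bromination of the N-substituted 2-acylpyrrole at its two positions remote from the carbonyl (the position next to the acyl group is the least reactive), with the guanidine protected from N-bromination as its guanidinium salt.

**Compound list**
1 | 2,2,2-trichloro-1-(1H-pyrrol-2-yl)ethanone | O=C(c1ccc[nH]1)C(Cl)(Cl)Cl | starting material
2 | 3-[(tert-butyldimethylsilyl)oxy]propan-1-amine | NCCCO[Si](C)(C)C(C)(C)C | starting material
3 | N-{3-[(tert-butyldimethylsilyl)oxy]propyl}-1H-pyrrole-2-carboxamide | O=C(NCCCO[Si](C)(C)C(C)(C)C)c1ccc[nH]1 | intermediate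
4 | ethyl glyoxylate (ethyl 2-oxoacetate) | CCOC(=O)C=O | starting material
5 | ethyl (±)-2-{3-[(tert-butyldimethylsilyl)oxy]propyl}-1-oxo-2,3-dihydro-1H-pyrrolo[1,2-c]imidazole-3-carboxylate | CCOC(=O)C1N(CCCO[Si](C)(C)C(C)(C)C)C(=O)c2cccn12 | intermediate
6 | S-methylisothiourea hemisulfate | CSC(N)=N.CSC(N)=N.OS(O)(=O)=O | starting material
7 | ethyl (±)-3-chloro-2-{3-[(tert-butyldimethylsilyl)oxy]propyl}-1-oxo-2,3-dihydro-1H-pyrrolo[1,2-c]imidazole-3-carboxylate | CCOC(=O)C1(Cl)N(CCCO[Si](C)(C)C(C)(C)C)C(=O)c2cccn12 | intermediate (not isolated)
8 | (±)-2'-{3-[(tert-butyldimethylsilyl)oxy]propyl}-2-(methylsulfanyl)-1H-spiro[imidazole-5,3'-pyrrolo[1,2-c]imidazole]-1',4(2'H)-dione | CSC1=NC(=O)C2(N1)N(CCCO[Si](C)(C)C(C)(C)C)C(=O)c3cccn23 | intermediate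
9 | tert-butyl (±)-2'-{3-[(tert-butyldimethylsilyl)oxy]propyl}-2-(methylsulfanyl)-1',4-dioxo-1',2'-dihydro-4H-spiro[imidazole-5,3'-pyrrolo[1,2-c]imidazole]-1-carboxylate | CSC1=NC(=O)C2(N1C(=O)OC(C)(C)C)N(CCCO[Si](C)(C)C(C)(C)C)C(=O)c3cccn23 | intermediate
10 | (5R)-enantiomer of 9 | CC(C)(C)[Si](C)(C)OCCCN1C(=O)c2cccn2[C@]13C(=O)N=C(SC)N3C(=O)OC(C)(C)C | intermediate
11 | tert-butyl (5R)-2'-(3-hydroxypropyl)-2-(methylsulfanyl)-1',4-dioxo-1',2'-dihydro-4H-spiro[imidazole-5,3'-pyrrolo[1,2-c]imidazole]-1-carboxylate | OCCCN1C(=O)c2cccn2[C@]13C(=O)N=C(SC)N3C(=O)OC(C)(C)C | intermediate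
12 | tert-butyl (5R)-2'-(3-iodopropyl)-2-(methylsulfanyl)-1',4-dioxo-1',2'-dihydro-4H-spiro[imidazole-5,3'-pyrrolo[1,2-c]imidazole]-1-carboxylate | ICCCN1C(=O)c2cccn2[C@]13C(=O)N=C(SC)N3C(=O)OC(C)(C)C | intermediate
13 | alkylsamarium diiodide derived from 12 (SmI2 in place of I at the chain end) | I[Sm](I)CCCN1C(=O)c2cccn2[C@]13C(=O)N=C(SC)N3C(=O)OC(C)(C)C | intermediate (not isolated)
14 | tetracyclic carbinolamine: rings A–D, SMe at ring D C2, Boc on ring D N1, pyrrole unbrominated; carbinol carbon R, aminal carbon R | CSC1=N[C@@]2(O)CCCN3C(=O)c4cccn4[C@@]32N1C(=O)OC(C)(C)C | intermediate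
15 | N1-Boc 2-aminoimidazoline tetracycle; carbinol carbon R, aminal carbon R | NC1=N[C@@]2(O)CCCN3C(=O)c4cccn4[C@@]32N1C(=O)OC(C)(C)C | intermediate
16 | debromo target; carbinol carbon R, aminal carbon R | NC1=N[C@@]2(O)CCCN3C(=O)c4cccn4[C@@]32N1 | intermediate
17 | target: dibromopyrrole tetracycle; carbinol carbon R, aminal carbon S | NC1=N[C@@]2(O)CCCN3C(=O)c4cc(Br)c(Br)n4[C@@]32N1 | target

**Totals**
Total step count: 11. Longest linear sequence: 11 steps (1 → 17).

**Steps most likely to fail**

Step 8. Electron transfer from SmI2 to the ring D carbonyl may compete with C–I activation and be followed by cleavage of a C–N bond at the spiro carbon; the organosamarium may also be protonated, or the samarium alkoxide may collapse by ring D opening and be reduced further. Fallback, from 12: t-BuLi (2.1 equiv) in Et2O/pentane at −100 °C should give, by iodine–lithium exchange, the 3-lithiopropyl compound F1, which on warming to −78 °C adds to the same carbonyl in the same 6-exo mode (anionic cyclisation of the Parham type, with no single-electron reductant present). Quenching with aqueous NH4Cl gives 14, where the route is rejoined.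

Step 3. Capture of the hindered, poorly stabilised cationic carbon by the isothiourea nitrogen may be slow, so that the chloride is lost to hydrolysis or the ester is consumed without spiro ring closure. Fallback, from 5, with the polarity of the carbon reversed:
- The LiN(iPr)2 enolate is trapped with di-tert-butyl azodicarboxylate (electrophilic amination) to give the hydrazinodicarboxylate F2.
- Its remaining N–H is alkylated with methyl bromoacetate and Cs2CO3 to give the N'-(methoxycarbonylmethyl) hydrazide F3.
- Warming F3 with the same base cleaves the N–N bond by E1cB loss of methyl N-Boc-iminoacetate and leaves the Boc-amino ester F4.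
- NH3 in MeOH converts the ester into the carboxamide F5.
- NaH and 1,1'-thiocarbonyldiimidazole bridge the two N–H groups to give the 1-Boc-2-thiohydantoin F6.
- MeI/K2CO3 methylates sulfur to give 9, with Boc already on N1, where the route is rejoined at step 5.

Step 9. Addition–elimination at the isothiourea carbon may be sluggish, and ammonia may meanwhile open the carbinolamine or remove the Boc group that activates the substitution. Fallback, from 14: 2,4-dimethoxybenzylamine, a stronger nucleophile than ammonia (with AgOTf as thiophile if needed), displaces the methylthio group to give the N-(2,4-dimethoxybenzyl)guanidine F7. TFA/Et3SiH then removes the benzyl group and the Boc group together and gives 16, where the route is rejoined at step 11.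

**Further compounds**
F1 | step 8 | 3-lithiopropyl analogue of 12 | [Li]CCCN1C(=O)c2cccn2[C@]13C(=O)N=C(SC)N3C(=O)OC(C)(C)C
F2 | step 3 | di-tert-butyl (±)-1-[3-(ethoxycarbonyl)-1-oxo-2-{3-[(tert-butyldimethylsilyl)oxy]propyl}-2,3-dihydro-1H-pyrrolo[1,2-c]imidazol-3-yl]hydrazine-1,2-dicarboxylate | CCOC(=O)C1(N(NC(=O)OC(C)(C)C)C(=O)OC(C)(C)C)N(CCCO[Si](C)(C)C(C)(C)C)C(=O)c2cccn12
F3 | step 3 | N'-(methoxycarbonylmethyl) derivative of F2 | CCOC(=O)C1(N(N(CC(=O)OC)C(=O)OC(C)(C)C)C(=O)OC(C)(C)C)N(CCCO[Si](C)(C)C(C)(C)C)C(=O)c2cccn12
F4 | step 3 | ethyl (±)-3-[(tert-butoxycarbonyl)amino]-2-{3-[(tert-butyldimethylsilyl)oxy]propyl}-1-oxo-2,3-dihydro-1H-pyrrolo[1,2-c]imidazole-3-carboxylate | CCOC(=O)C1(NC(=O)OC(C)(C)C)N(CCCO[Si](C)(C)C(C)(C)C)C(=O)c2cccn12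
F5 | step 3 | (±)-3-[(tert-butoxycarbonyl)amino]-2-{3-[(tert-butyldimethylsilyl)oxy]propyl}-1-oxo-2,3-dihydro-1H-pyrrolo[1,2-c]imidazole-3-carboxamide | NC(=O)C1(NC(=O)OC(C)(C)C)N(CCCO[Si](C)(C)C(C)(C)C)C(=O)c2cccn12
F6 | step 3 | (±)-spiro 1-Boc-2-thiohydantoin (C=S in place of C–SMe of 9, N3–H) | S=C1NC(=O)C2(N1C(=O)OC(C)(C)C)N(CCCO[Si](C)(C)C(C)(C)C)C(=O)c3cccn23
F7 | step 9 | N-(2,4-dimethoxybenzyl) derivative of 15 at the exocyclic guanidine nitrogen | COc1ccc(CNC2=N[C@@]3(O)CCCN4C(=O)c5cccn5[C@@]43N2C(=O)OC(C)(C)C)c(OC)c1
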